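The numbers in the tables were generated by integration for substances that don't exist; scatter was added.

Follow the ash flask to 6.0 d and say how other capture product and target share out.

| setting | ash | alder | flask |
|---|---|---|---|
| substrate | 0.050 M | 0.050 M | 0.050 M |
| first nucleophile | 0.060 M | 0.060 M | 0.0600 M |
| second nucleophile | 0.0475 M | 0.095 M | 0.0475 M |
| remark | the very flask that is asked about, followed so far | run made earlier |  |
| time |  |  | 6.0 d |

ash run (percent of the substrate charged)

| time / h | other capture product / % | target / % |
|---|---|---|
| 2.50 | 7.7 | 9.1 |
| 8.00 | 20.2 | 24.5 |
| 12.0 | 24.2 | 32.2 |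
| 20.0 | 32.4 | 40.3 |
| 30.0 | 36.2 | 44.8 |

alder run (percent of the substrate charged)

| time / d | other capture product / % | target / % |
|---|---|---|
| 0.500 | 36.7 | 22.2 |
| 0.833 | 47.6 | 28.4 |
| 1.67 | 54.7 | 33.7 |
| 3.00 | 56.6 | 34.2 |
| 6.00 | 56.3 | 34.3 |

(readings scatter by 0.5 percentage points)

1. share of other capture product in other capture product plus target at 1.0 h
2. share of other capture product in other capture product plus target at 6.0 d
3. which of other capture product and target there is more of at 6.0 d

- what was read earlier has a scatter of 0.5 percentage points, one standard deviation

I divided the ratio of other capture product to target by the ratio of the charges of second to first nucleophile and called this the preference, a selectivity factor: the last alder reading gave a preference of 1.04. The last ash reading gave 1.02, though the alder run held twice the second nucleophile of the ash run. In the ash run the share of other capture product read 45.8 % at 2.50 h and 44.7 % at 30.0 h. Carrying the alder preference to the ash charges, I reckoned a share of 45.1 % for both asked times.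

The forecast gave 45 % (range 43.3 % to 46.8 %) at 1.0 h and 44.8 % (range 43.7 % to 45.9 %) at 6.0 d, with target ahead, holding that “the two nucleophiles appear to compete for one species”.

The ash flask gave 45.2 % at 1.0 h and 44.5 % at 6.0 d, with target at 48.0 % and other capture product at 38.4 %, so the forecast held.

    second nucleophile ⇌ dormant form (K = 0.210, k = 2.50 × 10⁻⁴ s⁻¹)
    intermediate → side product (k = 2.30 × 10⁻⁵ s⁻¹)
    second nucleophile + intermediate → other capture product (k = 0.0270 M⁻¹ s⁻¹)
    substrate → intermediate (k = 2.50 × 10⁻⁵ s⁻¹)
    intermediate → solvolysis product (k = 2.70 × 10⁻⁴ s⁻¹)
    first nucleophile + intermediate → target (k = 0.0220 M⁻¹ s⁻¹)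

The end amounts of the ash flask give a preference of 1.01. In that flask 12.5 % of the substrate ended as solvolysis product, yet the step to it made no difference to the share. A neighbouring flask charged with 0.024 M of first nucleophile, other charges as in the ash flask, reckons with the alder preference to a share of 67.2 %. That neighbouring flask gave 66.6 % at 6.0 d, with target at 26.3 % and other capture product at 52.5 %.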